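The rate constants come from no measurement; what happens was integrated by code.

A small charge of E, 0.100 M, smaller than either partner's charge, was what L and Z fought over in each flask, and I wanted to know how much of it L would win.

in all of them: E 0.100 M; time 1.0 h
- Wednesday's: L 0.20 M (fed, over 25 min); Z 0.240 M; temperature 60 °C; all else is in the flask from the start; the feed brings no volume worth counting
- Monday's: L 0.20 M (fed, over 6.0 min); Z 0.240 M; temperature 60 °C; all else is in the flask from the start; the feed brings no volume worth counting
- Thursday's: L 0.20 M (fed, over 25 min); Z 0.240 M; the addition at 20 °C, then warmed to 60 °C; the feed brings no volume worth counting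
- Tuesday's: L 0.20 M; Z 0.240 M (fed, over 25 min); temperature 60 °C; all else is in the flask from the start; the feed brings no volume worth counting

    L + Z → L.Z (k1 = 3.7 /M/min, Ea1 = 63.0 kJ/mol)
    L + E → L.E (k2 = 23 /M/min, Ea2 = 60.0 kJ/mol)
    Z → D (k3 = 0.079 /min, Ea3 = 87.0 kJ/mol)
    E + Z → E.Z (k4 = 12 /M/min, Ea4 = 67.0 kJ/mol)
    2 Z → Z2 (k5 = 0.072 /M/min, Ea5 = 84.0 kJ/mol)
    (constants at 60 °C)

1. the flask that comes out highest in amount of L.E, in percent of the L charged; "all alike" if 1.5 percentage points covers them all (Wednesday's / Monday's / Thursday's / Tuesday's / all alike)
2. amount of L.E at the end, in percent of the L charged, Wednesday's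
3. amount of L.E at the end, in percent of the L charged, Monday's
4. amount of L.E at the end, in percent of the L charged, Thursday's
5. amount of L.E at the end, in percent of the L charged, Tuesday's

- where a step has two of a species, its rate is k times that concentration squared, and two are used at each turn
- the constants hold at 60 °C; other temperatures follow from the activation energies

E saw two rates: 23 /M/min times L and 12 /M/min times Z. The selectivity factor was 1.92, and my zero was the even case, where those two rates are equal and E goes evenly to L.E and E.Z. At the start of Wednesday's flask Z stood at its full charge, and with Z held there I reckoned E's life against Z at 0.347 min. L arrived by the feed, and with none of it consumed I reckoned 15.7 min of feeding to reach that even case. The life was far shorter than this parity time, so I expected E to go while L was still thin. Summing the rising L against E's decay gave the capture ratio, life over parity time, 2.22%, as the share of E reaching L.E.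

With Z taken as fixed, that put Wednesday's at 1.11% of the L charged. Monday's quicker feed gave a ratio of 9.24%, or 4.62%. Tuesday's swapped the roles: L stood and Z was fed, so with L held at its charge the same reckoning, constants exchanged, put 0.544% of E on the way to E.Z, leaving 49.7% of the L charged as L.E. Thursday's, with its cold addition, I left unreckoned.

The forecast said 1.5% for Wednesday's, 4.6% for Monday's, 16.7% for Thursday's and 49.5% for Tuesday's, with Tuesday's highest, on the ground that “the order of addition decides the outcome”. Its Wednesday's figure stood above mine.

The flasks gave 1.48%, 4.87%, 16.8% and 49.5% in that order, with Tuesday's highest.

Striking out the path from E + Z to E.Z took the gap between Tuesday's and Wednesday's from 48 percentage points to 0 points, the largest single effect. With the feed and the L charge held, the capture ratio goes with the inverse square of Z, so for Wednesday's recipe with 0.60 M of Z I reckoned 0.355% of E reaching L.E, or 0.177% of the L charged, and that flask gave 0.169%.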